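It is easy to plan the next flasks as if the capture agent went on working through the whole run. But its charge is 3.60 mM against 36 mM of starting complex, which makes it the limiting reagent of a one-to-one capture. We write its balance, assuming that each capture agent takes up one complex, one to one, and is lost with it. We call 10.0 % of the starting complex charged the capture ceiling, the capture agent charged over the starting complex charged. At any moment, the complex captured is this ceiling times the fraction of capture agent consumed.

all flasks: starting complex 36 mM
- larch: incoming ligand 25 mM; leaving ligand 18 mM; capture agent 3.6 mM; run made earlier
- cedar: incoming ligand 220 mM; leaving ligand 18 mM; capture agent 3.6 mM; run made earlier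
- autumn: incoming ligand 18.0 mM; leaving ligand 18.0 mM; capture agent 3.60 mM; time 10 min
- dawn: incoming ligand 90.0 mM; leaving ligand 18.0 mM; capture agent 3.60 mM; time 10 min
- summer: incoming ligand 144 mM; leaving ligand 18.0 mM; capture agent 3.60 mM; time 10 min

- larch (time / min: complex with two exchanged / %): 0.833: 0; 1.33: 1.1; 2.00: 0.4; 4.00: 0.9; 6.00: 1.4; 10.0: 1.5
- cedar (time / min: complex with two exchanged / %): 1.50: 22.1; 3.00: 16.5; 5.00: 13.9; 6.00: 11.3; 8.00: 9.5; 10.0: 8.6

(each reading ± 0.5 percentage points)

- what was read earlier has a scatter of 0.5 percentage points, one standard deviation

Larch and cedar both ran at one ceiling, so we leave the capture agent and the starting complex as charged, and we change the incoming ligand. The time must be held as well, because cedar fell from 22.1 % at 1.50 min to 8.6 % at 10.0 min, so a reading at another time is not comparable. Larch read 1.5 % at 10.0 min. Dawn, at 90.0 mM, and summer, at 144 mM, lie between the two runs. Autumn, at 18.0 mM, lies below larch's 25 mM, outside the span we have read.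

- amount of complex with two exchanged at the end, in percent of the starting complex charged, for each flask in turn (autumn, dawn, summer)

The forecast gives 1.1 %, 4.6 % and 6.6 % for autumn, dawn and summer, on the ground that “the dependence looks roughly first-power”. Our reckoning differs in kind: it gives no row, only a bound of 10.0 % on the complex captured.

The flasks give 0.520 %, 4.82 % and 6.77 %, within the forecast's margin.

    complex with one exchanged + incoming ligand ⇌ leaving ligand + complex with two exchanged (K = 0.200, k = 0.0950 M⁻¹ s⁻¹)
    complex with two exchanged → over-reaction product (k = 0.00610 s⁻¹)
    starting complex + incoming ligand ⇌ leaving ligand + complex with one exchanged (K = 0.660, k = 0.190 M⁻¹ s⁻¹)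
    complex with one exchanged + capture agent → trapped intermediate (k = 1.40 M⁻¹ s⁻¹)

Dawn has 0.00859 % of its capture agent's charge left at 10.0 min, so the balance gives 10.0 % captured, and dawn holds 10.0 % of trapped intermediate. Autumn, with 1.87 % left, gives 9.81 % and holds 9.81 %. In dawn, the complex with two exchanged has a half-life of 1.9 min by the step to over-reaction product alone, shorter than the 10 min of the run. Dawn's complex with two exchanged falls from 6.86 % at 5.00 min to 4.82 % at 10.0 min, while its over-reaction product reaches 23.0 %.

Readings and results were generated by integration with constants of no real substance; scatter was added.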